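All runs were computed from invented constants, and the scatter is random.

In the beta run 150 mM of substrate, the limiting reagent, meets 225 mM of reagent, yet product stands at 51.3 mM after 21 h. In the eta run, with twice the reagent, it stands at 76.8 mM. So a loss runs beside the main step, and reagent competes with it.

| flask | substrate | reagent | time |
|---|---|---|---|
| beta | 150 mM | 225 mM |  |
| eta | 150 mM | 450 mM |  |
| gamma | 37.0 mM | 56.0 mM | 21 h |

| beta run: time / h | beta run: [product] / mM | eta run: time / h | eta run: [product] / mM |
|---|---|---|---|
| 0.84 | 16.4 | 0.84 | 30.2 |
| 1.4 | 21.6 | 1.4 | 39.7 |
| 2.5 | 29.5 | 2.5 | 50.9 |
| 4.2 | 35.8 | 4.2 | 63.8 |
| 7.2 | 43.8 | 7.2 | 72.1 |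
| 12 | 48.4 | 12 | 73.7 |
| 21 | 51.3 | 21 | 76.8 |

(readings scatter by 0.8 mM)

* apparent order in [reagent] of the starting rate, round the charge of the beta run (the rate where two percent of its substrate have turned into product)
* product in the gamma run at 21 h, as a share of the substrate charged
* which of these the readings show (the second partner is lost by itself / nothing beyond the main steps / the product speeds the reaction / the product decays / the second partner pairs with itself / two substrates go astray together)

- Overall: substrate + reagent -> product.
- Constant volume, constant temperature.
- "The second partner" is reagent.
- An order is taken over about fifteen percent of the charge, up and down.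

From 4.2 h to 7.2 h the gap to the last reading shrinks by a factor of 2.07 in the beta run and 2.77 in the eta run, faster with more reagent. I therefore read the loss as two substrates going astray together.

Then both steps take two partners, and this gives a rule: divide both charges by one number at the same temperature, and the time to reach a given share of the charge is multiplied by that number. The gamma run is the beta run diluted, so I carry the beta-clock time, the asked time multiplied by c(substrate) in gamma over c(substrate) in beta.

What must you know well? The proportions first: c(reagent)/c(substrate) is 1.51 in gamma and 1.50 in beta, a difference of 0.901 %, and you can leave that aside. The scatter matters more, since one reading's 0.8 mM is 0.533 % of the beta charge. The rate constants don't enter this reckoning.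

The number itself: the beta-clock time is 5.18 h. A straight line between the beta readings on either side gives 38.4 mM, so my share is 25.6 %.

The forecast gave an order of 1.11, a share of 28 % (25 % to 31 %) and "two substrates go astray together", holding that “something removes a partner in parallel”. The simulation gives 1.1, 26.6 % and "two substrates go astray together".

    substrate + reagent → product (0.7776 M⁻¹ h⁻¹)
    2 substrate → homo dimer (2.722 M⁻¹ h⁻¹)

Both steps take two partners, so the beta clock holds. The beta run reaches a quarter of its charge at 4.42 h, earlier than the beta-clock time, and the gamma run does stand just past that share at 21 h. The loss of 2 substrate to homo dimer takes 25 percentage points off the gamma run, which is 34 % of what is missing there: without that step the gamma run stands at 51.7 % at 21 h, against 26.6 % with it.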